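**Retrosynthetic overview**
1. Target 16 comes from benzyl ester 15 by hydrogenolysis. The depside ester C–O bond of 15 is cut to the 4-OH of benzyl olivetolate 9 and aroyl chloride 14; that ring is bought as divarinol 10 and only functionalised (O-methylation, Vilsmeier formylation, Pinnick oxidation, chlorination).
2. 9 comes from benzodioxinone 8 by benzyloxide opening. The acetonide is exchanged for a benzyl ester before the depside bond is made, because freeing the acid from the acetonide needs hot hydroxide, which the aryl ester would not survive.
3. 8 comes from diketo-dioxinone 6, and this closes the only ring built in the route. The strategy rests on the 2,4-dioxygenated 6-pentylbenzoate ring being a folded tetraketide: the bond between its carboxyl-bearing C1 and its pentyl-bearing C6 (polyketide C2–C7) is made by aldol of dioxinone C5 onto the pentyl ketone, then aromatisation.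
4. 6 comes from the dianion of keto-dioxinone 3 and Weinreb amide 5 (from hexanoyl chloride 4); 3 comes from dioxinone 1 and acetyl chloride 2.

Key step: step 4

Remark on the chemistry: the target has no stereocentre or other stereogenic element, so it is achiral; the SMILES given is the full stereochemical description and no enantioselective step is needed.

**Route**

Step 1
Reactants: 1 2,2,6-trimethyl-4H-1,3-dioxin-4-one; 2 acetyl chloride
Product: 3 2,2-dimethyl-6-(2-oxopropyl)-4H-1,3-dioxin-4-one
Conditions: 1 (2 equiv), LiHMDS (2 equiv), THF, −78 °C; then 2 (1 equiv), −78 °C; aq. NH4Cl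
Reagents that add atoms: none
Why: γ-Deprotonation of the vinylogous ester gives the lithium dienolate, which undergoes Claisen-type C-acylation at the exocyclic methyl carbon, the second equivalent of dienolate taking up the proton of the more acidic product.

Step 2
Reactants: 4 hexanoyl chloride
Product: 5 N-methoxy-N-methylhexanamide
Conditions: MeNH(OMe)·HCl, Et3N (2.2 equiv), CH2Cl2, 0 °C → rt
Reagents that add atoms: N,O-dimethylhydroxylamine hydrochloride, CNOC.Cl
Why: Schotten–Baumann-type amide formation from an acid chloride gives the Weinreb amide, an acyl donor that cannot over-react with a carbanion.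

Step 3
Reactants: 3 2,2-dimethyl-6-(2-oxopropyl)-4H-1,3-dioxin-4-one; 5 N-methoxy-N-methylhexanamide
Product: 6 2,2-dimethyl-6-(2,4-dioxononyl)-4H-1,3-dioxin-4-one (largely enolised; used without prolonged storage)
Conditions: LDA (2.1 equiv), THF, −78 °C; then 5, −78 → −40 °C; cold 1 M HCl quench
Reagents that add atoms: none
Why: Huckin–Weiler-type dianion acylation: the first equivalent of base removes the proton of the doubly activated C1′ methylene and the second the terminal methyl, and the more basic terminal carbanion adds to the Weinreb amide to give a chelated tetrahedral intermediate that releases the 1,3-diketone only on acidic quench.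

Step 4
Reactants: 6 2,2-dimethyl-6-(2,4-dioxononyl)-4H-1,3-dioxin-4-one
Product: 8 7-hydroxy-2,2-dimethyl-5-pentyl-4H-benzo[d][1,3]dioxin-4-one, via cyclic aldol carbinol 7 (not isolated)
Conditions: Et3N (5 equiv), CH2Cl2, 4 Å MS, rt; dilute HCl wash
Reagents that add atoms: none
Why: Et3N reversibly enolises the chain, and the anion formed at the C1′ methylene is a dienolate of the vinylogous ester whose α-carbon (dioxinone C5) adds to the C4′ pentyl ketone to give carbinol 7, which loses water and enolises at the C2′ ketone to give the phenol. The closest known reaction type is the amine- or carbonate-promoted cycloaromatisation of diketo-dioxinones to isopropylidene-protected β-resorcylates, a laboratory version of the polyketide C2–C7 aldol. The benzene ring is closed in a 6-(enolexo)-exo-trig aldol, a favoured mode, and aromatisation makes the closure irreversible. No stereocentre remains, since the carbinol centre of 7 is formed racemic and is destroyed on dehydration. The step needs C-aldol at the terminal ketone in preference to O-cyclisation to a pyranone or Claisen-type closure; the intact dioxinone secures this because the carboxyl carbon is locked as a poorly electrophilic ketal-lactone and only C5 can reach the ketone through a six-membered transition state. The same mask holds the carboxyl and the C2 oxygen, so decarboxylation to olivetol cannot occur and only the hydroxyl para to the carboxyl emerges free.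

Step 5
Reactants: 8 7-hydroxy-2,2-dimethyl-5-pentyl-4H-benzo[d][1,3]dioxin-4-one
Product: 9 benzyl 2,4-dihydroxy-6-pentylbenzoate (benzyl olivetolate)
Conditions: BnOH (5 equiv), NaH (3 equiv), THF, 0 → 50 °C; cold 1 M HCl
Reagents that add atoms: benzyl alcohol, OCc1ccccc1
Why: Alkoxide transesterification (addition–elimination) at the lactone carbonyl of the salicylate acetonide, made irreversible because the expelled hemiketal alkoxide collapses to acetone and the 2-phenoxide.

Step 6
Reactants: 10 5-propylbenzene-1,3-diol (divarinol)
Product: 11 1,3-dimethoxy-5-propylbenzene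
Conditions: MeI (2.5 equiv), K2CO3, acetone, reflux
Reagents that add atoms: iodomethane, CI
Why: Williamson ether synthesis on both phenols, which are the only acidic sites.

Step 7
Reactants: 11 1,3-dimethoxy-5-propylbenzene
Product: 12 2,4-dimethoxy-6-propylbenzaldehyde
Conditions: POCl3, DMF, 0 → 70 °C; then ice–water, rt
Reagents that add atoms: N,N-dimethylformamide, CN(C)C=O; water, O
Why: Vilsmeier–Haack formylation occurs at the position ortho to propyl (para to one methoxyl, ortho to the other; the two such sites are equivalent) because the site between the two methoxyls is sterically shielded, as is known for orcinol dimethyl ether.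

Step 8
Reactants: 12 2,4-dimethoxy-6-propylbenzaldehyde
Product: 13 2,4-dimethoxy-6-propylbenzoic acid
Conditions: NaClO2, NaH2PO4, 2-methyl-2-butene (excess), t-BuOH/H2O, rt
Reagents that add atoms: sodium chlorite, [Na+].[O-]Cl=O
Why: Pinnick (Lindgren–Kraus) oxidation converts the aldehyde to the acid under mildly acidic conditions, with the alkene scavenging hypochlorous acid so that the electron-rich ring is not chlorinated.

Step 9
Reactants: 13 2,4-dimethoxy-6-propylbenzoic acid
Product: 14 2,4-dimethoxy-6-propylbenzoyl chloride (volatiles evaporated, used crude)
Conditions: (COCl)2 (1.5 equiv), DMF (cat.), CH2Cl2, 0 °C → rt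
Reagents that add atoms: oxalyl chloride, O=C(Cl)C(=O)Cl
Why: Acid chloride formation through the catalytic Vilsmeier chloroiminium species, under conditions that leave the aryl methyl ethers untouched.

Step 10
Reactants: 9 benzyl 2,4-dihydroxy-6-pentylbenzoate; 14 2,4-dimethoxy-6-propylbenzoyl chloride
Product: 15 benzyl 4-[(2,4-dimethoxy-6-propylbenzoyl)oxy]-2-hydroxy-6-pentylbenzoate
Conditions: 14 (1.1 equiv), Et3N, DMAP (cat.), CH2Cl2, 0 °C → rt
Reagents that add atoms: none
Why: DMAP-catalysed O-acylation should take place at the 4-hydroxyl, since the 2-hydroxyl is hydrogen-bonded to the ester carbonyl and flanked by the ester, which is the usual regiochemistry of depside couplings on 2,4-dihydroxybenzoate esters.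

Step 11
Reactants: 15 benzyl 4-[(2,4-dimethoxy-6-propylbenzoyl)oxy]-2-hydroxy-6-pentylbenzoate
Product: 16 4-[(2,4-dimethoxy-6-propylbenzoyl)oxy]-2-hydroxy-6-pentylbenzoic acid (target, CNP0324837.0)
Conditions: H2 (1 atm), 10% Pd/C, EtOAc, rt
Reagents that add atoms: none
Why: Catalytic hydrogenolysis cleaves only the benzylic C–O bond; the aryl ester, methyl ethers and arenes are inert at 1 atm, and the neutral room-temperature conditions avoid decarboxylation of the salicylic acid.

**Compound list**
1 | 2,2,6-trimethyl-4H-1,3-dioxin-4-one | CC1=CC(=O)OC(C)(C)O1 | starting material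
2 | acetyl chloride | CC(=O)Cl | starting material
3 | 2,2-dimethyl-6-(2-oxopropyl)-4H-1,3-dioxin-4-one | CC(=O)CC1=CC(=O)OC(C)(C)O1 | intermediate
4 | hexanoyl chloride | CCCCCC(=O)Cl | starting material
5 | N-methoxy-N-methylhexanamide | CCCCCC(=O)N(C)OC | intermediate
6 | 2,2-dimethyl-6-(2,4-dioxononyl)-4H-1,3-dioxin-4-one | CCCCCC(=O)CC(=O)CC1=CC(=O)OC(C)(C)O1 | intermediate
7 | 5-hydroxy-2,2-dimethyl-5-pentyl-5,6-dihydro-4H-benzo[d][1,3]dioxine-4,7(8H)-dione (racemic, not isolated) | CCCCCC1(O)CC(=O)CC2=C1C(=O)OC(C)(C)O2 | intermediate
8 | 7-hydroxy-2,2-dimethyl-5-pentyl-4H-benzo[d][1,3]dioxin-4-one | CCCCCc1cc(O)cc2OC(C)(C)OC(=O)c12 | intermediate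
9 | benzyl 2,4-dihydroxy-6-pentylbenzoate | CCCCCc1cc(O)cc(O)c1C(=O)OCc1ccccc1 | intermediate
10 | 5-propylbenzene-1,3-diol (divarinol) | CCCc1cc(O)cc(O)c1 | starting material
11 | 1,3-dimethoxy-5-propylbenzene | CCCc1cc(OC)cc(OC)c1 | intermediate
12 | 2,4-dimethoxy-6-propylbenzaldehyde | CCCc1cc(OC)cc(OC)c1C=O | intermediate
13 | 2,4-dimethoxy-6-propylbenzoic acid | CCCc1cc(OC)cc(OC)c1C(=O)O | intermediate
14 | 2,4-dimethoxy-6-propylbenzoyl chloride | CCCc1cc(OC)cc(OC)c1C(=O)Cl | intermediate
15 | benzyl 4-[(2,4-dimethoxy-6-propylbenzoyl)oxy]-2-hydroxy-6-pentylbenzoate | CCCCCc1cc(OC(=O)c2c(CCC)cc(OC)cc2OC)cc(O)c1C(=O)OCc1ccccc1 | intermediate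
16 | 4-[(2,4-dimethoxy-6-propylbenzoyl)oxy]-2-hydroxy-6-pentylbenzoic acid | CCCCCc1cc(OC(=O)c2c(CCC)cc(OC)cc2OC)cc(O)c1C(=O)O | target

**Step count**
Total: 11 steps. Longest linear sequence: 6 steps (1 → 3 → 6 → 8 → 9 → 15 → 16, steps 1, 3, 4, 5, 10, 11); the aroyl branch (steps 6–11) is equally long.

**Steps most likely to fail**

Step 4 (key step). Enolisation of the tricarbonyl chain may lead to O-cyclisation onto the dioxinone or to decomposition faster than the C-aldol, or the sequence may stall before dehydration. The fallback sets out from 6 and moves the same aldol to an open-chain ester. Heating 6 with benzyl alcohol in toluene at 110 °C should expel acetone by retro-hetero-Diels–Alder reaction to give the acylketene 3,5,7-trioxododec-1-en-1-one F2, which is trapped as benzyl 3,5,7-trioxododecanoate F3. Treatment of F3 with Cs2CO3 in THF and then acid (aldol, dehydration, enolisation) should give the benzyl resorcylate directly. This route comes back at 9 and bypasses 8 and step 5.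

Step 3. The terminal carbanion of the dianion may add too slowly to the amide at temperatures the dianion tolerates, so that proton exchange and self-condensation compete, and the sensitive product may cyclise partly on work-up. The fallback sets out from 3 and replaces the Claisen acylation by aldol addition and oxidation. The same dianion (LDA, THF, −78 °C) is treated with commercial hexanal, a far better electrophile, to give racemic 6-(4-hydroxy-2-oxononyl)-2,2-dimethyl-4H-1,3-dioxin-4-one F1. Oxidation of this β-hydroxy ketone with Dess–Martin periodinane (CH2Cl2, 0 °C → rt) removes the stereocentre and comes back to the route at 6.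

Step 5. Addition of benzyloxide to the lactone carbonyl is slowed by the para-phenoxide and by the ortho pentyl group, so that opening may be incomplete or, with adventitious water, give the acid and then decarboxylation. The fallback sets out from 8 and separates hydrolysis from esterification. Saponification with aqueous KOH in dioxane at moderate temperature and cold acidification should give 2,4-dihydroxy-6-pentylbenzoic acid F4 (olivetolic acid). Carboxylate-selective alkylation with benzyl bromide and KHCO3 in DMF at rt, which leaves the phenols unalkylated, comes back to the route at 9.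

**Further compounds**
F1 | step 3 | 6-(4-hydroxy-2-oxononyl)-2,2-dimethyl-4H-1,3-dioxin-4-one (racemic) | CCCCCC(O)CC(=O)CC1=CC(=O)OC(C)(C)O1
F2 | step 4 | 3,5,7-trioxododec-1-en-1-one (acylketene, transient) | CCCCCC(=O)CC(=O)CC(=O)C=C=O
F3 | step 4 | benzyl 3,5,7-trioxododecanoate | CCCCCC(=O)CC(=O)CC(=O)CC(=O)OCc1ccccc1
F4 | step 5 | 2,4-dihydroxy-6-pentylbenzoic acid (olivetolic acid) | CCCCCc1cc(O)cc(O)c1C(=O)O
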